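**Plan**

1. Retrosynthesis: the acetate is cut first. The lactone is then cut at O–C14 and C15–C16 with CO2 as the one-carbon piece, leading back to a 14-membered carbocycle with an ethynyl group on C1 and a cis 13,14-oxirane. The ring is cut at C8–C9 and the chain at C1–C14.
2. Enabling feature: C15 and C14 are 1,3-related through C1 and O13/O14 are vicinal, so a carboxylate created on C15 lies 5-exo to a C13–C14 oxirane. Its opening at C14 closes the γ-lactone ring (O, C16, C15, C1, C14) with inversion and frees O13.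
3. Forward: fragment 1 (C1–C8 plus C15/C17, steps 1–7) and fragment 2 (C9–C14, steps 8–14) are joined at C1–C14. The 13,14-oxirane and then the 3,4-oxirane are made on the open chain, the 14-membered ring closes at C8–C9, and the lactone ring and the acetate come last.
4. Stereochemistry: C12/C13 come from Brown crotylboration. C1 comes from a catalytic asymmetric alkynylation and is carried over with inversion in the allenylzinc addition, which also sets C14 (anti, Felkin). The cis 13,14-oxirane arises by double inversion of the anti diol, C3/C4 by Shi epoxidation, both E alkenes by syn metallation of alkynes, and C14 of the target by inversion in the key step.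

Key step: step 21

Remark: atoms are numbered as in cembranes. C1–C14 are the ring carbons (C1 bears C15, C14 the lactone oxygen, C13 the acetate; C4, C8 and C12 bear methyl groups), C16 is the lactone carbonyl and C17 the exocyclic methylene.
Remark: 2-[(4-methoxyphenyl)methoxy]acetaldehyde (12) is taken as a purchasable aldehyde.
Remark: the reagent enantiomers named in steps 6 and 8 are those expected from the accepted transition-state models; the product structures drawn define what is required.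

**Fragment 1 (steps 1–7)**

Step 1
Reactants: 1 pent-3-yn-1-ol
Product: 3 (3E)-4-bromopent-3-en-1-ol, via alkenylzirconocene 2 (not isolated)
Conditions: Cp2Zr(H)Cl (2.5 equiv), THF, 23 to 50 °C; then N-bromosuccinimide, 0 °C
Reagents that add atoms: N-bromosuccinimide O=C1CCC(=O)N1Br
Why: Syn hydrozirconation of the 2-alkyne, equilibrated by excess Cp2Zr(H)Cl so that zirconium sits on the methyl-bearing carbon, followed by bromodezirconation with retention should give the E-2-bromoalkene (hydrozirconation–halogenation).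

Step 2
Reactants: 3 (3E)-4-bromopent-3-en-1-ol
Product: 4 (2E)-2-bromo-5-iodopent-2-ene
Conditions: I2, PPh3, imidazole, CH2Cl2, 0 °C
Reagents that add atoms: iodine II
Why: The primary alcohol should be converted into the iodide by the phosphine–iodine (Appel-type) reaction without touching the alkenyl bromide.

Step 3
Reactants: 4 (2E)-2-bromo-5-iodopent-2-ene
Product: 5 (5E)-6-bromohept-5-en-1-yne
Conditions: LiC≡CH·H2NCH2CH2NH2, DMSO, 15 to 23 °C
Reagents that add atoms: lithium acetylide [Li]C#C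
Why: SN2 alkylation of lithium acetylide by the primary iodide in DMSO should give the terminal enyne, the alkenyl bromide being inert to the acetylide.

Step 4
Reactants: 5 (5E)-6-bromohept-5-en-1-yne
Product: 7 (3E,7E)-8-bromo-4-methylnona-3,7-dien-1-ol, via alkenylalane 6 (not isolated)
Conditions: Me3Al, Cp2ZrCl2 (20 mol %), CH2Cl2, 23 °C; then n-BuLi, THF, −78 °C; then ethylene oxide, −78 to 0 °C
Reagents that add atoms: trimethylaluminium C[Al](C)C; ethylene oxide C1CO1
Why: Zirconium-catalysed syn carboalumination of the terminal alkyne (Negishi carboalumination) sets the E trisubstituted C3=C4 alkene, and the derived alkenylalanate should open ethylene oxide with retention of the alkene geometry.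

Step 5
Reactants: 7 (3E,7E)-8-bromo-4-methylnona-3,7-dien-1-ol
Product: 8 (3E,7E)-8-bromo-4-methylnona-3,7-dienal
Conditions: Dess–Martin periodinane, pyridine, CH2Cl2, 0 °C
Reagents that add atoms: none
Why: Dess–Martin oxidation under buffered, non-enolising conditions should give the β,γ-unsaturated aldehyde without migration of the double bond.

Step 6
Reactants: 8 (3E,7E)-8-bromo-4-methylnona-3,7-dienal; 9 tert-butyl(ethynyl)dimethylsilane
Product: 10 (3R,5E,9E)-10-bromo-1-[tert-butyl(dimethyl)silyl]-6-methylundeca-5,9-dien-1-yn-3-ol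
Conditions: Me2Zn, (S,S)-ProPhenol (20 mol %), Ph3P=O (40 mol %), toluene, 4 °C
Reagents that add atoms: none
Why: Zinc–ProPhenol-catalysed enantioselective addition of the alkynylzinc to the aldehyde (catalytic asymmetric alkynylation) should set the propargylic carbinol C1, the ligand enantiomer being the one that delivers the R configuration.

Step 7
Reactants: 10 (3R,5E,9E)-10-bromo-1-[tert-butyl(dimethyl)silyl]-6-methylundeca-5,9-dien-1-yn-3-ol
Product: 11 (3R,5E,9E)-10-bromo-1-[tert-butyl(dimethyl)silyl]-6-methylundeca-5,9-dien-1-yn-3-yl methanesulfonate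
Conditions: MeSO2Cl, Et3N, CH2Cl2, −78 °C
Reagents that add atoms: methanesulfonyl chloride CS(=O)(=O)Cl
Why: Sulfonylation through sulfene takes place at oxygen with retention and installs the propargylic leaving group needed in step 15.

**Fragment 2 (steps 8–14)**

Step 8
Reactants: 12 2-[(4-methoxyphenyl)methoxy]acetaldehyde
Product: 14 (2R,3S)-1-[(4-methoxyphenyl)methoxy]-3-methylpent-4-en-2-ol, via borinate 13 (not isolated)
Conditions: cis-but-2-ene, KOt-Bu, n-BuLi, THF, −78 to −45 °C; (+)-Ipc2BOMe; BF3·OEt2, −78 °C; then NaOH, H2O2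
Reagents that add atoms: cis-but-2-ene C/C=C\C
Why: Brown (Z)-crotylboration through a chair transition state should give the syn homoallylic alcohol, the isopinocampheyl groups of (+)-Ipc2BOMe selecting the aldehyde face that makes C13 R and C12 S.

Step 9
Reactants: 14 (2R,3S)-1-[(4-methoxyphenyl)methoxy]-3-methylpent-4-en-2-ol
Product: 15 triethyl{[(2R,3S)-1-[(4-methoxyphenyl)methoxy]-3-methylpent-4-en-2-yl]oxy}silane
Conditions: Et3SiCl, imidazole, CH2Cl2, 0 °C
Reagents that add atoms: chlorotriethylsilane CC[Si](CC)(CC)Cl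
Why: Silylation of the secondary alcohol protects O13 as an ether that mild acid removes later without loss of the alkynylsilane.

Step 10
Reactants: 15 triethyl{[(2R,3S)-1-[(4-methoxyphenyl)methoxy]-3-methylpent-4-en-2-yl]oxy}silane
Product: 17 (3S,4R)-5-[(4-methoxyphenyl)methoxy]-3-methyl-4-[(triethylsilyl)oxy]pentan-1-ol, via alkylborane 16 (not isolated)
Conditions: 9-BBN, THF, 0 to 23 °C; then NaOH, H2O2
Reagents that add atoms: hydrogen peroxide OO
Why: 9-BBN should add to the monosubstituted alkene at its terminal carbon and oxidation with retention gives the primary alcohol (hydroboration–oxidation).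

Step 11
Reactants: 17 (3S,4R)-5-[(4-methoxyphenyl)methoxy]-3-methyl-4-[(triethylsilyl)oxy]pentan-1-ol
Product: 18 (3S,4R)-5-[(4-methoxyphenyl)methoxy]-3-methyl-4-[(triethylsilyl)oxy]pentanal
Conditions: Dess–Martin periodinane, pyridine, CH2Cl2, 0 °C
Reagents that add atoms: none
Why: Dess–Martin oxidation should give the aldehyde, whose stereocentres are β and γ to the carbonyl and cannot epimerise.

Step 12
Reactants: 18 (3S,4R)-5-[(4-methoxyphenyl)methoxy]-3-methyl-4-[(triethylsilyl)oxy]pentanal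
Product: 19 triethyl{[(2R,3S)-1-[(4-methoxyphenyl)methoxy]-3-methylhex-5-en-2-yl]oxy}silane
Conditions: Ph3PCH3Br, KN(SiMe3)2, THF, −78 to 0 °C
Reagents that add atoms: methyltriphenylphosphonium bromide C[P+](c1ccccc1)(c1ccccc1)c1ccccc1.[Br-]
Why: Wittig methylenation should turn the aldehyde into the terminal alkene that later becomes the C9 borane.

Step 13
Reactants: 19 triethyl{[(2R,3S)-1-[(4-methoxyphenyl)methoxy]-3-methylhex-5-en-2-yl]oxy}silane
Product: 20 (2R,3S)-3-methyl-2-[(triethylsilyl)oxy]hex-5-en-1-ol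
Conditions: DDQ, CH2Cl2–pH 7 buffer, 0 °C
Reagents that add atoms: none
Why: Oxidative cleavage of the 4-methoxybenzyl ether by DDQ should free the primary alcohol while the triethylsilyl ether and the alkene stay intact.

Step 14
Reactants: 20 (2R,3S)-3-methyl-2-[(triethylsilyl)oxy]hex-5-en-1-ol
Product: 21 (2R,3S)-3-methyl-2-[(triethylsilyl)oxy]hex-5-enal
Conditions: Dess–Martin periodinane, pyridine, CH2Cl2, 0 °C
Reagents that add atoms: none
Why: Dess–Martin oxidation should give the α-silyloxy aldehyde, which is used at once so that C13 does not epimerise.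

**Union, ring closure and end game (steps 15–22)**

Step 15
Reactants: 11 (3R,5E,9E)-10-bromo-1-[tert-butyl(dimethyl)silyl]-6-methylundeca-5,9-dien-1-yn-3-yl methanesulfonate; 21 (2R,3S)-3-methyl-2-[(triethylsilyl)oxy]hex-5-enal
Product: 23 (4S,5R,6S,7S,9E,13E)-14-bromo-7-{[tert-butyl(dimethyl)silyl]ethynyl}-4,10-dimethyl-5-[(triethylsilyl)oxy]pentadeca-1,9,13-trien-6-ol, via allenylzinc 22 (not isolated)
Conditions: Pd(OAc)2 (5 mol %), PPh3 (5 mol %), Et2Zn (3 equiv), THF, −78 to −20 °C
Reagents that add atoms: none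
Why: Zerovalent palladium should displace the propargylic mesylate in an anti SN2′ sense much faster than it inserts into the trisubstituted alkenyl bromide at −20 °C, Et2Zn then gives a configurationally defined allenylzinc, and its addition through a cyclic SE2′ transition state to the Felkin face of the α-silyloxy aldehyde (matched pair) should set C1 (S) and C14 (S) anti to each other and C14 anti to C13 (Marshall propargylation).

Step 16
Reactants: 23 (4S,5R,6S,7S,9E,13E)-14-bromo-7-{[tert-butyl(dimethyl)silyl]ethynyl}-4,10-dimethyl-5-[(triethylsilyl)oxy]pentadeca-1,9,13-trien-6-ol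
Product: 24 (4S,5R,6S,7S,9E,13E)-14-bromo-7-{[tert-butyl(dimethyl)silyl]ethynyl}-4,10-dimethylpentadeca-1,9,13-triene-5,6-diol
Conditions: pyridinium p-toluenesulfonate (10 mol %), MeOH, 0 to 23 °C
Reagents that add atoms: none
Why: Acid-catalysed methanolysis should remove the secondary triethylsilyl ether selectively, the alkynyl tert-butyldimethylsilyl group being stable to acid.

Step 17
Reactants: 24 (4S,5R,6S,7S,9E,13E)-14-bromo-7-{[tert-butyl(dimethyl)silyl]ethynyl}-4,10-dimethylpentadeca-1,9,13-triene-5,6-diol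
Product: 27 (2R,3S)-2-[(2S)-pent-4-en-2-yl]-3-{(3S,5E,9E)-10-bromo-1-[tert-butyl(dimethyl)silyl]-6-methylundeca-5,9-dien-1-yn-3-yl}oxirane, via cyclic orthoacetate 25 (not isolated), via bromo acetate 26 (not isolated)
Conditions: MeC(OMe)3, pyridinium p-toluenesulfonate (2 mol %), CH2Cl2, 23 °C; then AcBr, CH2Cl2, 0 °C; then K2CO3, MeOH, 23 °C
Reagents that add atoms: none
Why: In the Kolb–Sharpless sequence bromide opens the acetoxonium ion with inversion and the alkoxide freed by methanolysis displaces bromide with a second inversion, so the anti diol should give the cis oxirane with both C–O configurations retained, whichever carbon bromide attacks.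

Step 18
Reactants: 27 (2R,3S)-2-[(2S)-pent-4-en-2-yl]-3-{(3S,5E,9E)-10-bromo-1-[tert-butyl(dimethyl)silyl]-6-methylundeca-5,9-dien-1-yn-3-yl}oxirane
Product: 28 (2R,3S)-2-[(2S)-pent-4-en-2-yl]-3-{(1S)-1-{[(2R,3R)-3-[(3E)-4-bromopent-3-en-1-yl]-3-methyloxiran-2-yl]methyl}-3-[tert-butyl(dimethyl)silyl]prop-2-yn-1-yl}oxirane
Conditions: D-fructose-derived Shi ketone (30 mol %), KHSO5 (as 2KHSO5·KHSO4·K2SO4), K2CO3, Bu4NHSO4, MeCN–CH2(OMe)2–aq. Na2B4O7, 0 °C
Reagents that add atoms: potassium peroxymonosulfate [K+].[O-]S(=O)(=O)OO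
Why: The dioxirane of the Shi epoxidation should attack only the electron-rich trisubstituted C3=C4 alkene (the bromoalkene is deactivated, the monosubstituted alkene is slow), and its spiro transition state should deliver the 3R,4R oxirane under reagent control.

Step 19
Reactants: 28 (2R,3S)-2-[(2S)-pent-4-en-2-yl]-3-{(1S)-1-{[(2R,3R)-3-[(3E)-4-bromopent-3-en-1-yl]-3-methyloxiran-2-yl]methyl}-3-[tert-butyl(dimethyl)silyl]prop-2-yn-1-yl}oxirane
Product: 30 (1S,3R,4R,7E,12S,13R,14S)-1-{[tert-butyl(dimethyl)silyl]ethynyl}-3,4:13,14-diepoxy-4,8,12-trimethylcyclotetradec-7-ene, via alkylborane 29 (not isolated)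
Conditions: 9-BBN, THF, 23 °C; then slow addition to Pd(dppf)Cl2 (20 mol %), AsPh3 (40 mol %), Cs2CO3, DMF–THF–H2O, 50 °C, 2 mM
Reagents that add atoms: none
Why: 9-BBN should add only to the terminal alkene, and B-alkyl Suzuki–Miyaura coupling with the alkenyl bromide under high dilution should close the 14-membered ring at C8–C9 with retention of the E geometry.

Step 20
Reactants: 30 (1S,3R,4R,7E,12S,13R,14S)-1-{[tert-butyl(dimethyl)silyl]ethynyl}-3,4:13,14-diepoxy-4,8,12-trimethylcyclotetradec-7-ene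
Product: 31 (1S,3R,4R,7E,12S,13R,14S)-3,4:13,14-diepoxy-1-ethynyl-4,8,12-trimethylcyclotetradec-7-ene
Conditions: Bu4NF, THF, 0 °C
Reagents that add atoms: none
Why: Fluoride should cleave the C(sp)–Si bond and free the terminal alkyne without opening either oxirane (protodesilylation).

Step 21
Reactants: 31 (1S,3R,4R,7E,12S,13R,14S)-3,4:13,14-diepoxy-1-ethynyl-4,8,12-trimethylcyclotetradec-7-ene
Product: 34 (1S,3R,4R,7E,12S,13R,14R)-3,4-epoxy-13-hydroxycembra-7,15(17)-dien-16,14-olide, via alkenylboronate 32 (not isolated), via potassium carboxylate 33 (not isolated)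
Conditions: (SIMes)CuCl (5 mol %), NaOt-Bu (5 mol %), B2pin2 (1.05 equiv), MeOH (1.2 equiv), THF, −40 to 0 °C; then (IPr)CuCl (5 mol %), KOt-Bu (2.2 equiv), CO2 (1 atm), THF, 65 °C; then aq. NaH2PO4 (pH 4.5), 23 °C
Reagents that add atoms: carbon dioxide O=C=O
Why: Proposed new method: a carbene-ligated copper boryl adds syn across the terminal alkyne with boron on the internal carbon C15 and methanol protonates the alkenylcopper, so that the 1,1-disubstituted alkenylboronate serves as a relay; after KOt-Bu and CO2 are added the boronate passes its alkenyl group to copper, the alkenylcopper inserts CO2 to form the C15–C16 bond, and the carboxylate then opens the cis 13,14-oxirane at C14 to form the O–C14 bond and release the C13 alkoxide. The closest known reaction types are the copper-catalysed α-selective protoboration of terminal alkynes, the copper-catalysed carboxylation of alkenylboronic esters with CO2 and the lactonisation of γ,δ-epoxy carboxylates, whose one-pot relay ending in oxirane opening has not been shown. The γ-lactone ring closes in the 5-exo-tet mode at C14, which should outrun 6-endo attack at C13 and 6-exo attack on the 3,4-oxirane at C3, and the mildly acidic quench completes the closure. C14 is set by inversion at the oxirane carbon (S to R), C13 keeps the configuration it had in the oxirane, and the cis ring fusion follows from the anti C1/C14 relationship fixed in step 15. The step needs boron on the internal alkyne carbon, which the N-aryl carbene ligand and the branched, oxygen-flanked propargylic carbon C1 should favour, and it needs full consumption of the alkyne before base and CO2 are added so that no alkynyl C–H carboxylation occurs.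

Step 22
Reactants: 34 (1S,3R,4R,7E,12S,13R,14R)-3,4-epoxy-13-hydroxycembra-7,15(17)-dien-16,14-olide
Product: 35 eupalmerin acetate
Conditions: Ac2O, pyridine, 4-(dimethylamino)pyridine (cat.), CH2Cl2, 0 °C
Reagents that add atoms: acetic anhydride CC(=O)OC(C)=O
Why: Acylation of the secondary alcohol under nucleophilic catalysis should give the acetate without touching the lactone or the oxirane.

**Compound list**

1 | pent-3-yn-1-ol | CC#CCCO | starting material
2 | O-zirconated (E)-alkenylzirconocene from 1 (Cp drawn σ-bonded) | C/C(=C\CCO[Zr](Cl)(C1C=CC=C1)C1C=CC=C1)[Zr](Cl)(C1C=CC=C1)C1C=CC=C1 | intermediate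
3 | (3E)-4-bromopent-3-en-1-ol | C/C(Br)=C\CCO | intermediate
4 | (2E)-2-bromo-5-iodopent-2-ene | C/C(Br)=C\CCI | intermediate
5 | (5E)-6-bromohept-5-en-1-yne | C/C(Br)=C\CCC#C | intermediate
6 | [(1E,5E)-6-bromo-2-methylhepta-1,5-dien-1-yl]dimethylalumane | C/C(Br)=C\CC/C(C)=C/[Al](C)C | intermediate
7 | (3E,7E)-8-bromo-4-methylnona-3,7-dien-1-ol | C/C(Br)=C\CC/C(C)=C/CCO | intermediate
8 | (3E,7E)-8-bromo-4-methylnona-3,7-dienal | C/C(Br)=C\CC/C(C)=C/CC=O | intermediate
9 | tert-butyl(ethynyl)dimethylsilane | C#C[Si](C)(C)C(C)(C)C | starting material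
10 | (3R,5E,9E)-10-bromo-1-[tert-butyl(dimethyl)silyl]-6-methylundeca-5,9-dien-1-yn-3-ol | CC(C)(C)[Si](C)(C)C#C[C@H](O)C/C=C(C)/CC/C=C(\C)Br | intermediate
11 | (3R,5E,9E)-10-bromo-1-[tert-butyl(dimethyl)silyl]-6-methylundeca-5,9-dien-1-yn-3-yl methanesulfonate | CC(C)(C)[Si](C)(C)C#C[C@H](OS(C)(=O)=O)C/C=C(C)/CC/C=C(\C)Br | intermediate
12 | 2-[(4-methoxyphenyl)methoxy]acetaldehyde | COc1ccc(COCC=O)cc1 | starting material
13 | diisopinocampheylborinate of 14 | COc1ccc(COC[C@H](OB([C@H]2C[C@H]3C[C@@H]([C@@H]2C)C3(C)C)[C@H]2C[C@H]3C[C@@H]([C@@H]2C)C3(C)C)[C@@H](C)C=C)cc1 | intermediate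
14 | (2R,3S)-1-[(4-methoxyphenyl)methoxy]-3-methylpent-4-en-2-ol | COc1ccc(COC[C@H](O)[C@@H](C)C=C)cc1 | intermediate
15 | triethyl{[(2R,3S)-1-[(4-methoxyphenyl)methoxy]-3-methylpent-4-en-2-yl]oxy}silane | COc1ccc(COC[C@H](O[Si](CC)(CC)CC)[C@@H](C)C=C)cc1 | intermediate
16 | B-alkyl-9-borabicyclo[3.3.1]nonane from 15 | COc1ccc(COC[C@H](O[Si](CC)(CC)CC)[C@@H](C)CCB2C3CCCC2CCC3)cc1 | intermediate
17 | (3S,4R)-5-[(4-methoxyphenyl)methoxy]-3-methyl-4-[(triethylsilyl)oxy]pentan-1-ol | COc1ccc(COC[C@H](O[Si](CC)(CC)CC)[C@@H](C)CCO)cc1 | intermediate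
18 | (3S,4R)-5-[(4-methoxyphenyl)methoxy]-3-methyl-4-[(triethylsilyl)oxy]pentanal | COc1ccc(COC[C@H](O[Si](CC)(CC)CC)[C@@H](C)CC=O)cc1 | intermediate
19 | triethyl{[(2R,3S)-1-[(4-methoxyphenyl)methoxy]-3-methylhex-5-en-2-yl]oxy}silane | COc1ccc(COC[C@H](O[Si](CC)(CC)CC)[C@@H](C)CC=C)cc1 | intermediate
20 | (2R,3S)-3-methyl-2-[(triethylsilyl)oxy]hex-5-en-1-ol | OC[C@H](O[Si](CC)(CC)CC)[C@@H](C)CC=C | intermediate
21 | (2R,3S)-3-methyl-2-[(triethylsilyl)oxy]hex-5-enal | O=C[C@H](O[Si](CC)(CC)CC)[C@@H](C)CC=C | intermediate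
22 | ethyl(allenyl)zinc from 11, one axial isomer with zinc anti to the departed mesylate (axis not encoded) | CC[Zn]C(=C=CC/C=C(C)/CC/C=C(\C)Br)[Si](C)(C)C(C)(C)C | intermediate
23 | (4S,5R,6S,7S,9E,13E)-14-bromo-7-{[tert-butyl(dimethyl)silyl]ethynyl}-4,10-dimethyl-5-[(triethylsilyl)oxy]pentadeca-1,9,13-trien-6-ol | CC(C)(C)[Si](C)(C)C#C[C@H](C/C=C(C)/CC/C=C(\C)Br)[C@H](O)[C@H](O[Si](CC)(CC)CC)[C@@H](C)CC=C | intermediate
24 | (4S,5R,6S,7S,9E,13E)-14-bromo-7-{[tert-butyl(dimethyl)silyl]ethynyl}-4,10-dimethylpentadeca-1,9,13-triene-5,6-diol | CC(C)(C)[Si](C)(C)C#C[C@H](C/C=C(C)/CC/C=C(\C)Br)[C@H](O)[C@H](O)[C@@H](C)CC=C | intermediate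
25 | cyclic orthoacetate (2-methoxy-2-methyl-1,3-dioxolane) of diol 24 | CC(C)(C)[Si](C)(C)C#C[C@H](C/C=C(C)/CC/C=C(\C)Br)[C@@H]1OC(C)(OC)O[C@@H]1[C@@H](C)CC=C | intermediate
26 | (4S,5S,6S,7S,9E,13E)-5,14-dibromo-7-{[tert-butyl(dimethyl)silyl]ethynyl}-4,10-dimethylpentadeca-1,9,13-trien-6-yl acetate (regioisomer drawn; the other converges on 27) | CC(C)(C)[Si](C)(C)C#C[C@H](C/C=C(C)/CC/C=C(\C)Br)[C@H](OC(C)=O)[C@@H](Br)[C@@H](C)CC=C | intermediate
27 | (2R,3S)-2-[(2S)-pent-4-en-2-yl]-3-{(3S,5E,9E)-10-bromo-1-[tert-butyl(dimethyl)silyl]-6-methylundeca-5,9-dien-1-yn-3-yl}oxirane | CC(C)(C)[Si](C)(C)C#C[C@H](C/C=C(C)/CC/C=C(\C)Br)[C@@H]1O[C@@H]1[C@@H](C)CC=C | intermediate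
28 | (2R,3S)-2-[(2S)-pent-4-en-2-yl]-3-{(1S)-1-{[(2R,3R)-3-[(3E)-4-bromopent-3-en-1-yl]-3-methyloxiran-2-yl]methyl}-3-[tert-butyl(dimethyl)silyl]prop-2-yn-1-yl}oxirane | CC(C)(C)[Si](C)(C)C#C[C@H](C[C@H]2O[C@]2(C)CC/C=C(\C)Br)[C@@H]1O[C@@H]1[C@@H](C)CC=C | intermediate
29 | B-alkyl-9-borabicyclo[3.3.1]nonane from 28 (boron on C9) | CC(C)(C)[Si](C)(C)C#C[C@H](C[C@H]2O[C@]2(C)CC/C=C(\C)Br)[C@@H]1O[C@@H]1[C@@H](C)CCCB1C2CCCC1CCC2 | intermediate
30 | (1S,3R,4R,7E,12S,13R,14S)-1-{[tert-butyl(dimethyl)silyl]ethynyl}-3,4:13,14-diepoxy-4,8,12-trimethylcyclotetradec-7-ene | CC(C)(C)[Si](C)(C)C#C[C@@H]1C[C@H]2O[C@]2(C)CC/C=C(C)/CCC[C@H](C)[C@H]3O[C@@H]13 | intermediate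
31 | (1S,3R,4R,7E,12S,13R,14S)-3,4:13,14-diepoxy-1-ethynyl-4,8,12-trimethylcyclotetradec-7-ene | C#C[C@@H]1C[C@H]2O[C@]2(C)CC/C=C(C)/CCC[C@H](C)[C@H]3O[C@@H]13 | intermediate
32 | 1-[1-(4,4,5,5-tetramethyl-1,3,2-dioxaborolan-2-yl)ethenyl] analogue of 31 | C=C(B1OC(C)(C)C(C)(C)O1)[C@@H]1C[C@H]2O[C@]2(C)CC/C=C(C)/CCC[C@H](C)[C@H]3O[C@@H]13 | intermediate
33 | potassium 2-[(1S,3R,4R,7E,12S,13R,14S)-3,4:13,14-diepoxy-4,8,12-trimethylcyclotetradec-7-en-1-yl]prop-2-enoate | [K+].[O-]C(=O)C(=C)[C@@H]1C[C@H]2O[C@]2(C)CC/C=C(C)/CCC[C@H](C)[C@H]3O[C@@H]13 | intermediate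
34 | (1S,3R,4R,7E,12S,13R,14R)-3,4-epoxy-13-hydroxycembra-7,15(17)-dien-16,14-olide | C=C1C(=O)O[C@H]2[C@H](O)[C@@H](C)CCC/C(C)=C/CC[C@@]3(C)O[C@@H]3C[C@@H]12 | intermediate
35 | eupalmerin acetate, (1S,3R,4R,7E,12S,13R,14R)-13-acetoxy-3,4-epoxycembra-7,15(17)-dien-16,14-olide | C=C1C(=O)O[C@H]2[C@H](OC(C)=O)[C@@H](C)CCC/C(C)=C/CC[C@@]3(C)O[C@@H]3C[C@@H]12 | target

**Step count and risks**

Total step count: 22. Longest linear sequence: 15 steps (steps 1–7 or 8–14, then 15–22).

Steps most likely to fail: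

1. Step 21 (proposed new method). Boron may be delivered to the terminal instead of the internal alkyne carbon, which would lead to the linear acrylate, or base may open or eliminate an oxirane before CO2 is captured. Fallback with known chemistry, setting out from 31: ruthenium-catalysed Markovnikov hydrosilylation ([Cp*Ru(MeCN)3]PF6, BnMe2SiH, acetone, 0 °C) would give the 1,1-disubstituted alkenylsilane F1. Iododesilylation (N-iodosuccinimide, 2,6-lutidine, (CF3)2CHOH, 0 °C) would give the 2-iodoalkene F2. Iodine–lithium exchange (t-BuLi, Et2O, −78 °C) and CO2 would give the lithium acrylate F3, which on buffering to pH 4.5 (aq. NaH2PO4) would close onto the 13,14-oxirane and come back to the route at 34.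

2. Step 19. Intermolecular coupling to oligomers or protodeboronation of the alkylborane may outrun ring closure. Fallback, setting out from 28: hydroboration–oxidation (9-BBN; then NaBO3) would give the primary alcohol F4, mesylation the mesylate F5, and NaI in acetone the primary iodide F6. LiCl-promoted zinc insertion (Zn, LiCl, THF) would give the alkylzinc iodide F7, and slow addition of F7 to Pd(t-Bu3P)2 in THF–N-methylpyrrolidone (intramolecular Negishi coupling) would close the ring and come back to the route at 30.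

3. Step 15. Zerovalent palladium may insert into the C–Br bond in competition with the mesylate, or the facial selectivity at the aldehyde may be eroded. Fallback without palladium, setting out from 10: ClCO2Me and pyridine would give the propargylic methyl carbonate F8. Copper-catalysed anti SN2′ borylation (CuOt-Bu, Xantphos, B2pin2, THF) would give the axially chiral allenylboronate F9. Uncatalysed addition of F9 to aldehyde 21 through the same cyclic transition state (toluene, 23 °C), followed by aqueous work-up, would come back to the route at 23.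

Further compounds
F1 | step 21 | 1-[1-(benzyldimethylsilyl)ethenyl] analogue of 31 | C=C([Si](C)(C)Cc1ccccc1)[C@@H]1C[C@H]2O[C@]2(C)CC/C=C(C)/CCC[C@H](C)[C@H]3O[C@@H]13
F2 | step 21 | 1-(1-iodoethenyl) analogue of 31 | C=C(I)[C@@H]1C[C@H]2O[C@]2(C)CC/C=C(C)/CCC[C@H](C)[C@H]3O[C@@H]13
F3 | step 21 | lithium 2-[(1S,3R,4R,7E,12S,13R,14S)-3,4:13,14-diepoxy-4,8,12-trimethylcyclotetradec-7-en-1-yl]prop-2-enoate | [Li+].[O-]C(=O)C(=C)[C@@H]1C[C@H]2O[C@]2(C)CC/C=C(C)/CCC[C@H](C)[C@H]3O[C@@H]13
F4 | step 19 | primary alcohol from 28 (C9–OH) | CC(C)(C)[Si](C)(C)C#C[C@H](C[C@H]2O[C@]2(C)CC/C=C(\C)Br)[C@@H]1O[C@@H]1[C@@H](C)CCCO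
F5 | step 19 | methanesulfonate of F4 | CC(C)(C)[Si](C)(C)C#C[C@H](C[C@H]2O[C@]2(C)CC/C=C(\C)Br)[C@@H]1O[C@@H]1[C@@H](C)CCCOS(C)(=O)=O
F6 | step 19 | primary iodide from F5 | CC(C)(C)[Si](C)(C)C#C[C@H](C[C@H]2O[C@]2(C)CC/C=C(\C)Br)[C@@H]1O[C@@H]1[C@@H](C)CCCI
F7 | step 19 | alkylzinc iodide from F6 | CC(C)(C)[Si](C)(C)C#C[C@H](C[C@H]2O[C@]2(C)CC/C=C(\C)Br)[C@@H]1O[C@@H]1[C@@H](C)CCC[Zn]I
F8 | step 15 | methyl carbonate of 10 | CC(C)(C)[Si](C)(C)C#C[C@H](OC(=O)OC)C/C=C(C)/CC/C=C(\C)Br
F9 | step 15 | allenylboronate from F8, one axial isomer (axis not encoded) | CC(C)(C)[Si](C)(C)C(B1OC(C)(C)C(C)(C)O1)=C=CC/C=C(C)/CC/C=C(\C)Br
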